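At the first reading, 10.0 min into the midnight flask, substrate stands at 2%, so its consumption belongs to the lowest rung of the ladder, the minutes before that reading. No reading reaches 5.0 s or 5.0 min, so my reckoning covers the hours.

| flask | substrate | other conformer | remark | time |
|---|---|---|---|---|
| midnight | 1 M | 0.50 M | the very flask that is asked about, followed so far |  |
| winter | 1 M | 0.34 M | run made earlier |  |
| flask | 1.0 M | 0.500 M |  | 6.0 h |

midnight run (percent of the substrate and other conformer together charged)

| time / min | isomer of the product A / % | target / % | substrate / % |
|---|---|---|---|
| 10.0 | 59 | 3 | 2 |
| 25.0 | 52 | 2 | 0 |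
| 50.0 | 49 | 1 | 0 |
| 80.0 | 46 | 3 | 0 |

winter run (percent of the substrate and other conformer together charged)

| time / h | isomer of the product A / % | target / % | substrate / % |
|---|---|---|---|
| 0.200 | 59 | 5 | 0 |
| 0.417 | 53 | 4 | 1 |
| 1.00 | 46 | 0 | 2 |
| 2.50 | 29 | 3 | 0 |

(scatter of a reading: 2 percentage points)

- ratio of isomer of the product A to target at 5.0 s
- ratio of isomer of the product A to target at 5.0 min
- ratio of isomer of the product A to target at 6.0 h
- which of isomer of the product A and target there is more of at 6.0 h



The next rung is hours. In the midnight flask, isomer of the product A falls from 59% to 46%, while target scatters between 1% and 3%. In the winter flask at 2.50 h, the three readings add up to 32.0%, so the rest stands in something unread.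

The midnight readings give k_d = 0.213 h⁻¹, my drain constant: the logarithm of the first over the last reading of isomer of the product A, divided by the time between them. The winter readings give 0.309 h⁻¹, but I keep the midnight value, as that is the flask asked about. Its half-life, 3.25 h, is shorter than the 6.0 h asked. Reckoning without a floor, k_d carries the midnight flask from its first reading to 17.0% of isomer of the product A at 6.0 h. That is more than the 5% read for target in the winter flask at 0.200 h, so I expect isomer of the product A to lead.

The forecast gives ratios of 25, 24 and 5, with isomer of the product A ahead, and has target forming “in parallel with A, at a fixed ratio near 25”. Its 13% of isomer of the product A at the end is lower than my figure.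

The flask gives ratios of 0.921, 4.01 and 4.64, with isomer of the product A ahead.

    substrate ⇌ other conformer (K = 1.14, k = 1.93 min⁻¹)
    substrate → target (k = 0.381 min⁻¹)
    other conformer → isomer of the product A (k = 0.620 min⁻¹)
    target ⇌ isomer of the product A (K = 1.57, k = 0.00715 min⁻¹)
    target ⇌ isomer of the product B (K = 24.0, k = 0.304 min⁻¹)
    2 substrate → homo dimer (k = 2.55 × 10⁻⁴ M⁻¹ min⁻¹)

The flask holds 16.2% of isomer of the product A at 6.0 h, against my 17.0%. Target then has a forward half-life of 2.3 min towards isomer of the product B, far shorter than 6.0 h, and is made 1.03 times as fast as it is used up, a quasi-steady intermediate at 3.50%.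

In the neighbouring flask, with 2.0 M of other conformer, I start from the same first reading of isomer of the product A, since it was 59% at both earlier loadings, and k_d again gives 17.0%. The neighbouring flask, as computed, ends with 16.9% of isomer of the product A, at a ratio to target of 4.86.

(The runs are simulated for an exercise.)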